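**Plan**
- Retrosynthesis: the C15 methyl and hydroxyl are taken back to a C14 vinyl group. The lactone O–C14 bond is then cut (allyl C–O), followed by C14=C15 (cross-metathesis), the ring bond C2–C7 of the bromocyclohexane (bromonium/allylsilane cyclisation), C1–C2 and C3–C20 (alkyne carbometalation/benzylation), C4–C5 (triflate alkylation) and C12–C13 (allyl–allyl coupling).
- Forward: the C5–C15 chain is built from geranyl acetate and the hydroxybenzoate is attached. The cyclohexane ring closes first, the C10–C11 epoxide follows, and the 15-membered lactone ring closes fourth from the end.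
- Stereochemistry: C6 and C7 come from a titanium-mediated enantioselective bromochlorination and are relayed to C2 by a chair bromonium cyclisation. C10/C11 come from a Shi epoxidation, and C14 from a chiral iridium–phosphoramidite catalyst.
- Enabling feature: in the 15-membered lactone ring the ring oxygen sits on C14, a secondary carbon whose neighbour C15 is the carbinol carbon. C14–C15–C16 can therefore be an allyl unit whose substituted end (C14) is attacked by the benzoate oxygen.

Key step: step 16

Remark (numbering): C1 is the benzylic CH2; C2–C7 is the cyclohexane (C3 carries the methylidene carbon C20, C6 the bromine, C7 is quaternary); C8–C13 is the chain with the C10–C11 epoxide; C14 is the lactone carbinol; C15 is the CMe2OH carbon; C16 is the vinyl CH2 that becomes one of its methyls.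
Remark (assumption): the ligand antipodes in steps 4, 12 and 16 are assigned from the established facial rules of these catalyst families and are assumed to hold for the present substrates.

**Step 1**
Reactants: 1 geranyl acetate
Product: 2 (2E,6E)-8-hydroxy-3,7-dimethylocta-2,6-dien-1-yl acetate
Conditions: SeO2 (cat.), t-BuOOH, salicylic acid (cat.), CH2Cl2, rt
Reagents that add atoms: tert-butyl hydroperoxide, CC(C)(C)OO
Why: Riley-type allylic oxidation, in which the ene/[2,3]-sigmatropic sequence of SeO2 hydroxylates the (E)-methyl of the electron-rich terminal alkene while the 2,3-alkene is deactivated by the allylic acetate.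

**Step 2**
Reactants: 2 (2E,6E)-8-hydroxy-3,7-dimethylocta-2,6-dien-1-yl acetate
Product: 3 (2E,6E)-8-bromo-3,7-dimethylocta-2,6-dien-1-yl acetate
Conditions: CBr4, PPh3, CH2Cl2, 0 °C
Reagents that add atoms: carbon tetrabromide, BrC(Br)(Br)Br
Why: Appel bromination of the primary allylic alcohol under neutral conditions, without allylic transposition or loss of alkene geometry.

**Step 3**
Reactants: 3 (2E,6E)-8-bromo-3,7-dimethylocta-2,6-dien-1-yl acetate
Product: 4 (2E,6E)-3,7-dimethylundeca-2,6,10-trien-1-ol
Conditions: allylMgBr (3.5 equiv), THF, −78 °C to 0 °C; aq. NH4Cl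
Reagents that add atoms: allylmagnesium bromide, C=CC[Mg]Br
Why: uncatalysed allyl Grignard coupling at the unhindered primary allylic bromide (SN2, forming C12–C13), while the excess reagent adds twice to the acetate and frees the primary alcohol in the same flask.

**Step 4**
Reactants: 4 (2E,6E)-3,7-dimethylundeca-2,6,10-trien-1-ol
Product: 5 (2S,3R,6E)-2-bromo-3-chloro-3,7-dimethylundeca-6,10-dien-1-ol
Conditions: NBS, ClTi(OiPr)3, chiral tridentate Schiff-base (salicylaldimine amino-alcohol) ligand (20 mol%, antipode giving the 2S,3R adduct), hexanes, −20 °C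
Reagents that add atoms: N-bromosuccinimide, O=C1CCC(=O)N1Br; chlorotitanium triisopropoxide, CC(C)O[Ti](Cl)(OC(C)C)OC(C)C
Why: hydroxyl-directed catalytic enantioselective bromochlorination, in which the titanium-bound allylic alkoxide restricts anti addition to the 2,3-alkene (bromine at the secondary carbon, chloride at the tertiary one) and the ligand fixes the face, setting the future C6 (S) and C7 of the target.

**Step 5**
Reactants: 5 (2S,3R,6E)-2-bromo-3-chloro-3,7-dimethylundeca-6,10-dien-1-ol
Product: 6 (2S,3R,6E)-2-bromo-3-chloro-3,7-dimethylundeca-6,10-dien-1-yl trifluoromethanesulfonate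
Conditions: Tf2O, 2,6-lutidine, CH2Cl2, −78 °C
Reagents that add atoms: trifluoromethanesulfonic anhydride, O=S(=O)(OS(=O)(=O)C(F)(F)F)C(F)(F)F
Why: standard O-triflation of a primary alcohol with a hindered pyridine base, giving a leaving group reactive enough for C-alkylation at −78 °C.

**Step 6**
Reactants: 6 (2S,3R,6E)-2-bromo-3-chloro-3,7-dimethylundeca-6,10-dien-1-yl trifluoromethanesulfonate
Product: 7 [(5S,6R,9E)-5-bromo-6-chloro-6,10-dimethyltetradeca-9,13-dien-1-yn-1-yl]trimethylsilane
Conditions: 1-(trimethylsilyl)propyne, n-BuLi, THF, −78 °C; then 6, −78 °C to −40 °C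
Reagents that add atoms: 1-(trimethylsilyl)propyne, CC#C[Si](C)(C)C
Why: SN2 alkylation of the propargylic lithium reagent at its CH2 terminus by the primary triflate (three-carbon propargylation forming C4–C5), run cold so that elimination and attack at the secondary bromide or tertiary chloride should not compete.

**Step 7**
Reactants: 7 [(5S,6R,9E)-5-bromo-6-chloro-6,10-dimethyltetradeca-9,13-dien-1-yn-1-yl]trimethylsilane
Product: 8 (5S,6R,9E)-5-bromo-6-chloro-6,10-dimethyltetradeca-9,13-dien-1-yne
Conditions: K2CO3 (cat.), MeOH, 0 °C to rt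
Reagents that add atoms: none
Why: base-catalysed protodesilylation of the alkynylsilane by methanol, mild enough to leave both alkyl halides untouched.

**Step 8**
Reactants: 9 methyl 4-hydroxy-3-methylbenzoate
Product: 10 methyl 3-methyl-4-[(triisopropylsilyl)oxy]benzoate
Conditions: i-Pr3SiCl, imidazole, DMF, rt
Reagents that add atoms: chlorotriisopropylsilane, CC(C)[Si](Cl)(C(C)C)C(C)C
Why: standard silylation of the phenol, the bulky silyl ether being chosen to survive HFIP and the basic epoxidation medium of step 12.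

**Step 9**
Reactants: 10 methyl 3-methyl-4-[(triisopropylsilyl)oxy]benzoate
Product: 11 methyl 3-(bromomethyl)-4-[(triisopropylsilyl)oxy]benzoate
Conditions: NBS, AIBN (cat.), PhCF3, 80 °C
Reagents that add atoms: N-bromosuccinimide, O=C1CCC(=O)N1Br
Why: Wohl–Ziegler radical bromination at the only benzylic position, the ester-deactivated ring resisting electrophilic bromination.

**Step 10**
Reactants: 8 (5S,6R,9E)-5-bromo-6-chloro-6,10-dimethyltetradeca-9,13-dien-1-yne; 11 methyl 3-(bromomethyl)-4-[(triisopropylsilyl)oxy]benzoate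
Product: 14 methyl 3-[(2Z,6S,7R,10E)-6-bromo-7-chloro-7,11-dimethyl-3-(trimethylsilylmethyl)pentadeca-2,10,14-trien-1-yl]-4-[(triisopropylsilyl)oxy]benzoate, via alkenylcopper 12 (not isolated), via alkenylzinc bromide 13 (not isolated)
Conditions: Me3SiCH2MgCl, CuBr·SMe2, Et2O–Me2S, −25 °C to 0 °C; then ZnBr2, THF, Pd(PPh3)4 (5 mol%), 11, 0 °C to rt
Reagents that add atoms: (trimethylsilyl)methylmagnesium chloride, C[Si](C)(C)C[Mg]Cl
Why: syn-carbocupration of the terminal alkyne puts CH2SiMe3 on the inner carbon and copper on the terminal one, and transmetalation to zinc followed by palladium-catalysed Negishi-type coupling with the benzylic bromide proceeds with retention, so the arylmethyl group ends cis to CH2SiMe3, i.e. the (Z)-allylsilane.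

**Step 11**
Reactants: 14 methyl 3-[(2Z,6S,7R,10E)-6-bromo-7-chloro-7,11-dimethyl-3-(trimethylsilylmethyl)pentadeca-2,10,14-trien-1-yl]-4-[(triisopropylsilyl)oxy]benzoate
Product: 15 methyl 3-{[(1R,2S,3S)-3-bromo-2-methyl-2-[(3E)-4-methylocta-3,7-dien-1-yl]-6-methylidenecyclohexyl]methyl}-4-[(triisopropylsilyl)oxy]benzoate
Conditions: (CF3)2CHOH, 2,6-di-tert-butyl-4-methylpyridine (0.2 equiv), 0 °C to rt
Reagents that add atoms: none
Why: enantiospecific solvolytic bromonium polyene cyclisation, in which the tertiary C7 chloride ionises with participation of the C6 bromine and the (Z)-allylsilane attacks C7 through C2 in a chair transition state anti to bromine (C8 and the arylmethyl group equatorial, giving C2 R and C7 S), loss of silicon fixing the exocyclic C3 methylidene.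

**Step 12**
Reactants: 15 methyl 3-{[(1R,2S,3S)-3-bromo-2-methyl-2-[(3E)-4-methylocta-3,7-dien-1-yl]-6-methylidenecyclohexyl]methyl}-4-[(triisopropylsilyl)oxy]benzoate
Product: 16 methyl 3-{[(1R,2S,3S)-3-bromo-2-{2-[(2S,3S)-3-(but-3-en-1-yl)-3-methyloxiran-2-yl]ethyl}-2-methyl-6-methylidenecyclohexyl]methyl}-4-[(triisopropylsilyl)oxy]benzoate
Conditions: L-fructose-derived Shi ketone (30 mol%), Oxone (2KHSO5·KHSO4·K2SO4), K2CO3, Bu4NHSO4 (cat.), MeCN–CH2(OMe)2–aq. Na2B4O7/Na2EDTA buffer, 0 °C
Reagents that add atoms: potassium peroxymonosulfate (Oxone), [K+].[O-]S(=O)(=O)OO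
Why: Shi asymmetric epoxidation, in which the chiral dioxirane attacks the electron-rich trisubstituted C10=C11 alkene in preference to the 1,1-disubstituted and monosubstituted alkenes through a spiro transition state that should give the (10S,11S) epoxide under reagent control.

**Step 13**
Reactants: 16 methyl 3-{[(1R,2S,3S)-3-bromo-2-{2-[(2S,3S)-3-(but-3-en-1-yl)-3-methyloxiran-2-yl]ethyl}-2-methyl-6-methylidenecyclohexyl]methyl}-4-[(triisopropylsilyl)oxy]benzoate
Product: 17 3-{[(1R,2S,3S)-3-bromo-2-{2-[(2S,3S)-3-(but-3-en-1-yl)-3-methyloxiran-2-yl]ethyl}-2-methyl-6-methylidenecyclohexyl]methyl}-4-hydroxybenzoic acid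
Conditions: LiOH, THF–MeOH–H2O, 45 °C; cold aq. NaH2PO4 work-up
Reagents that add atoms: lithium hydroxide, [Li+].[OH-]
Why: saponification of the aryl methyl ester with deliberate concurrent cleavage of the hydroxide-labile aryl silyl ether, the equatorial neopentyl-type bromide and the trisubstituted epoxide being inert to hydroxide.

**Step 14**
Reactants: 17 3-{[(1R,2S,3S)-3-bromo-2-{2-[(2S,3S)-3-(but-3-en-1-yl)-3-methyloxiran-2-yl]ethyl}-2-methyl-6-methylidenecyclohexyl]methyl}-4-hydroxybenzoic acid
Product: 19 3-{[(1R,2S,3S)-3-bromo-2-{2-[(2S,3S)-3-(but-3-en-1-yl)-3-methyloxiran-2-yl]ethyl}-2-methyl-6-methylidenecyclohexyl]methyl}-4-[(tert-butyldimethylsilyl)oxy]benzoic acid, via bis-silyl compound 18 (not isolated)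
Conditions: t-BuMe2SiCl (2.5 equiv), imidazole, DMF, rt; then MeOH–H2O, NaHCO3 (cat.), 0 °C to rt
Reagents that add atoms: tert-butyldimethylsilyl chloride, CC(C)(C)[Si](C)(C)Cl
Why: standard hydroxy-acid protection, silylation of phenol and carboxylate being followed by selective solvolysis of the far more labile silyl ester under near-neutral conditions that spare the epoxide.

**Step 15**
Reactants: 19 3-{[(1R,2S,3S)-3-bromo-2-{2-[(2S,3S)-3-(but-3-en-1-yl)-3-methyloxiran-2-yl]ethyl}-2-methyl-6-methylidenecyclohexyl]methyl}-4-[(tert-butyldimethylsilyl)oxy]benzoic acid; 20 allyl methyl carbonate (5 equiv)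
Product: 21 seco acid, 3-{[(1R,2S,3S)-3-bromo-2-{2-[(2S,3S)-3-{(3E)-5-[(methoxycarbonyl)oxy]pent-3-en-1-yl}-3-methyloxiran-2-yl]ethyl}-2-methyl-6-methylidenecyclohexyl]methyl}-4-[(tert-butyldimethylsilyl)oxy]benzoic acid
Conditions: second-generation Hoveyda–Grubbs catalyst RuCl2(=CH-C6H4-2-OiPr)(H2IMes) (5 mol%), CH2Cl2, 40 °C
Reagents that add atoms: none
Why: olefin cross-metathesis of the monosubstituted C14 alkene with excess allyl methyl carbonate should give mainly the thermodynamically preferred (E)-allylic carbonate, the hindered 1,1-disubstituted exocyclic alkene, the epoxide and the free acid being tolerated by the ruthenium carbene.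

**Step 16**
Reactants: 21 seco acid with (E)-allylic methyl carbonate
Product: 22 C14-vinyl macrolactone silyl ether, (2R,6S,7S,10S,11S,14S) in target numbering
Conditions: [Ir(cod)Cl]2 (4 mol%), (Ra,R,R)-O,O′-(1,1′-binaphthyl-2,2′-diyl) N,N-bis(1-phenylethyl)phosphoramidite (8 mol%), pre-activated with n-PrNH2 (then removed); i-Pr2NEt (1.2 equiv), THF, 35 °C, slow addition of 21 to about 1 mM
Reagents that add atoms: none
Why: Proposed new method: the cyclometalated iridium–phosphoramidite complex (monovalent iridium) ionises the (E)-allylic methyl carbonate to a π-allyl complex of trivalent iridium, the expelled methyl carbonate collapses to CO2 and methoxide, which deprotonates the benzoic acid, and the carboxylate oxygen attacks the substituted allyl terminus C14 on the face opposite the metal. The closest known reaction type is the intermolecular iridium–phosphoramidite branched- and enantioselective allylic substitution of linear carbonates with carboxylate (and phenoxide) nucleophiles; running it as a ring closure is the new element. The 15-membered lactone ring closes by O–C14 bond formation, an exo attack of the tethered carboxylate on the inner allyl carbon, the alternative attack at C16 leading to a 17-membered linear isomer. The new C14 centre (S) is controlled by the ligand, which fixes the allyl face open to the nucleophile, so that it does not depend on the distant C2, C6, C7, C10 and C11 centres. The step needs branched regioselectivity, a single nucleophile and monomeric closure: the first is intrinsic to this catalyst class, the second is secured by the silylated phenol and the absence of any free hydroxyl, and the third by slow addition at high dilution together with the much faster ionisation of a carbonate than of the product benzoate.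

**Step 17**
Reactants: 22 C14-vinyl macrolactone silyl ether
Product: 23 C14-acetyl macrolactone silyl ether (C15 methyl ketone)
Conditions: PdCl2(Quinox) [Quinox = 2-(4,5-dihydrooxazol-2-yl)quinoline] (5 mol%), AgSbF6 (12 mol%), aq. t-BuOOH, CH2Cl2, 0 °C to rt
Reagents that add atoms: tert-butyl hydroperoxide, CC(C)(C)OO
Why: Wacker-type oxidation with the quinoline–oxazoline complex of divalent palladium and TBHP gives methyl ketones from protected allylic alcohols with Markovnikov selectivity, the 1,1-disubstituted exocyclic alkene is not a substrate, and C14 is not touched.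

**Step 18**
Reactants: 23 C14-acetyl macrolactone silyl ether
Product: 24 bromophycolide F tert-butyldimethylsilyl ether
Conditions: CeCl3 (anhydrous), MeMgBr, THF, −78 °C; AcOH/THF quench at −78 °C, then aq. NH4Cl
Reagents that add atoms: methylmagnesium bromide, C[Mg]Br
Why: organocerium addition, the weakly basic and oxophilic methylcerium reagent adding to the ketone without enolising the α-acyloxy centre C14 and faster than to the hindered lactone or the epoxide, while the cold acidic quench should prevent acyl migration to the new tertiary alkoxide.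

**Step 19**
Reactants: 24 bromophycolide F tert-butyldimethylsilyl ether
Product: 25 bromophycolide F
Conditions: Bu4NF, AcOH (1:1), THF, 0 °C
Reagents that add atoms: none
Why: fluoride cleavage of the aryl silyl ether, buffered with acetic acid so that lactone, epoxide and tertiary alcohol are left alone and no acyl shift occurs.

**Compound list**
1 | geranyl acetate, (2E)-3,7-dimethylocta-2,6-dien-1-yl acetate | CC(=O)OC/C=C(\C)CCC=C(C)C | starting material
2 | (2E,6E)-8-hydroxy-3,7-dimethylocta-2,6-dien-1-yl acetate | CC(=O)OC/C=C(\C)CC/C=C(\C)CO | intermediate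
3 | (2E,6E)-8-bromo-3,7-dimethylocta-2,6-dien-1-yl acetate | CC(=O)OC/C=C(\C)CC/C=C(\C)CBr | intermediate
4 | (2E,6E)-3,7-dimethylundeca-2,6,10-trien-1-ol | OC/C=C(\C)CC/C=C(\C)CCC=C | intermediate
5 | (2S,3R,6E)-2-bromo-3-chloro-3,7-dimethylundeca-6,10-dien-1-ol | OC[C@H](Br)[C@@](Cl)(C)CC/C=C(\C)CCC=C | intermediate
6 | (2S,3R,6E)-2-bromo-3-chloro-3,7-dimethylundeca-6,10-dien-1-yl trifluoromethanesulfonate | O=S(=O)(OC[C@H](Br)[C@@](Cl)(C)CC/C=C(\C)CCC=C)C(F)(F)F | intermediate
7 | [(5S,6R,9E)-5-bromo-6-chloro-6,10-dimethyltetradeca-9,13-dien-1-yn-1-yl]trimethylsilane | C[Si](C)(C)C#CCC[C@H](Br)[C@@](Cl)(C)CC/C=C(\C)CCC=C | intermediate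
8 | (5S,6R,9E)-5-bromo-6-chloro-6,10-dimethyltetradeca-9,13-dien-1-yne | C#CCC[C@H](Br)[C@@](Cl)(C)CC/C=C(\C)CCC=C | intermediate
9 | methyl 4-hydroxy-3-methylbenzoate | COC(=O)c1ccc(O)c(C)c1 | starting material
10 | methyl 3-methyl-4-[(triisopropylsilyl)oxy]benzoate | COC(=O)c1ccc(O[Si](C(C)C)(C(C)C)C(C)C)c(C)c1 | intermediate
11 | methyl 3-(bromomethyl)-4-[(triisopropylsilyl)oxy]benzoate | COC(=O)c1ccc(O[Si](C(C)C)(C(C)C)C(C)C)c(CBr)c1 | intermediate
12 | (Z)-alkenylcopper from syn-addition of Me3SiCH2Cu to 8 (Cu on the terminal carbon, cis to CH2SiMe3) | C[Si](C)(C)C/C(=C\[Cu])CC[C@H](Br)[C@@](Cl)(C)CC/C=C(\C)CCC=C | intermediate (not isolated)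
13 | corresponding (Z)-alkenylzinc bromide | C[Si](C)(C)C/C(=C\[Zn]Br)CC[C@H](Br)[C@@](Cl)(C)CC/C=C(\C)CCC=C | intermediate (not isolated)
14 | methyl 3-[(2Z,6S,7R,10E)-6-bromo-7-chloro-7,11-dimethyl-3-(trimethylsilylmethyl)pentadeca-2,10,14-trien-1-yl]-4-[(triisopropylsilyl)oxy]benzoate | COC(=O)c1ccc(O[Si](C(C)C)(C(C)C)C(C)C)c(C/C=C(\C[Si](C)(C)C)CC[C@H](Br)[C@@](Cl)(C)CC/C=C(\C)CCC=C)c1 | intermediate
15 | methyl 3-{[(1R,2S,3S)-3-bromo-2-methyl-2-[(3E)-4-methylocta-3,7-dien-1-yl]-6-methylidenecyclohexyl]methyl}-4-[(triisopropylsilyl)oxy]benzoate | C=C1CC[C@H](Br)[C@@](C)(CC/C=C(\C)CCC=C)[C@@H]1Cc1cc(ccc1O[Si](C(C)C)(C(C)C)C(C)C)C(=O)OC | intermediate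
16 | methyl 3-{[(1R,2S,3S)-3-bromo-2-{2-[(2S,3S)-3-(but-3-en-1-yl)-3-methyloxiran-2-yl]ethyl}-2-methyl-6-methylidenecyclohexyl]methyl}-4-[(triisopropylsilyl)oxy]benzoate | C=C1CC[C@H](Br)[C@@](C)(CC[C@@H]2O[C@@]2(C)CCC=C)[C@@H]1Cc1cc(ccc1O[Si](C(C)C)(C(C)C)C(C)C)C(=O)OC | intermediate
17 | 3-{[(1R,2S,3S)-3-bromo-2-{2-[(2S,3S)-3-(but-3-en-1-yl)-3-methyloxiran-2-yl]ethyl}-2-methyl-6-methylidenecyclohexyl]methyl}-4-hydroxybenzoic acid | C=C1CC[C@H](Br)[C@@](C)(CC[C@@H]2O[C@@]2(C)CCC=C)[C@@H]1Cc1cc(ccc1O)C(=O)O | intermediate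
18 | tert-butyldimethylsilyl ester of 19 (aryl silyl ether and silyl ester) | C=C1CC[C@H](Br)[C@@](C)(CC[C@@H]2O[C@@]2(C)CCC=C)[C@@H]1Cc1cc(ccc1O[Si](C)(C)C(C)(C)C)C(=O)O[Si](C)(C)C(C)(C)C | intermediate (not isolated)
19 | 3-{[(1R,2S,3S)-3-bromo-2-{2-[(2S,3S)-3-(but-3-en-1-yl)-3-methyloxiran-2-yl]ethyl}-2-methyl-6-methylidenecyclohexyl]methyl}-4-[(tert-butyldimethylsilyl)oxy]benzoic acid | C=C1CC[C@H](Br)[C@@](C)(CC[C@@H]2O[C@@]2(C)CCC=C)[C@@H]1Cc1cc(ccc1O[Si](C)(C)C(C)(C)C)C(=O)O | intermediate
20 | allyl methyl carbonate | C=CCOC(=O)OC | starting material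
21 | seco acid with (E)-allylic methyl carbonate, 3-{[(1R,2S,3S)-3-bromo-2-{2-[(2S,3S)-3-{(3E)-5-[(methoxycarbonyl)oxy]pent-3-en-1-yl}-3-methyloxiran-2-yl]ethyl}-2-methyl-6-methylidenecyclohexyl]methyl}-4-[(tert-butyldimethylsilyl)oxy]benzoic acid | C=C1CC[C@H](Br)[C@@](C)(CC[C@@H]2O[C@@]2(C)CC/C=C/COC(=O)OC)[C@@H]1Cc1cc(ccc1O[Si](C)(C)C(C)(C)C)C(O)=O | intermediate
22 | C14-vinyl macrolactone silyl ether (15-membered benzoate lactone; 2R,6S,7S,10S,11S,14S; C14 bears vinyl; phenol as TBS ether) | C=C1CC[C@H](Br)[C@@]2(C)CC[C@@H]3O[C@@]3(C)CC[C@@H](C=C)OC(=O)c3ccc(O[Si](C)(C)C(C)(C)C)c(c3)C[C@H]12 | intermediate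
23 | C14-acetyl macrolactone silyl ether (same stereodescriptors; C14 bears C(=O)CH3) | C=C1CC[C@H](Br)[C@@]2(C)CC[C@@H]3O[C@@]3(C)CC[C@@H](C(C)=O)OC(=O)c3ccc(O[Si](C)(C)C(C)(C)C)c(c3)C[C@H]12 | intermediate
24 | bromophycolide F tert-butyldimethylsilyl ether (C14 bears C(CH3)2OH) | C=C1CC[C@H](Br)[C@@]2(C)CC[C@@H]3O[C@@]3(C)CC[C@@H](C(C)(C)O)OC(=O)c3ccc(O[Si](C)(C)C(C)(C)C)c(c3)C[C@H]12 | intermediate
25 | bromophycolide F | C=C1CC[C@H](Br)[C@@]2(C)CC[C@@H]3O[C@@]3(C)CC[C@@H](C(C)(C)O)OC(=O)c3ccc(O)c(c3)C[C@H]12 | target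

**Step count**
Total: 19 steps. Longest linear sequence: 17 steps (steps 1–7 and 10–19); steps 8–9 make the arene fragment.

**The three steps most likely to fail**

1. Step 16 (the step proposed as a new method). The ring closure may be slower than intermolecular esterification, the branched allylic benzoate may re-ionise on the catalyst and drift to the linear 17-membered isomer or epimerise at C14, and the free acid may deactivate the cyclometalated catalyst. The fallback uses known chemistry only, sets out from 16 and returns at 22. Cross-metathesis of 16 with 20 under the conditions of step 15 would give the methyl ester allylic carbonate F1. An intermolecular iridium–phosphoramidite allylic hydroxylation with KHCO3 as hydroxide surrogate (same ligand antipode) would then set C14 and give the (14S)-allylic alcohol F2. Saponification with LiOH would give the dihydroxy acid F3. Treatment with t-BuMe2SiCl/Et3N in CH2Cl2 silylates phenol and carboxylate much faster than the secondary allylic alcohol and passes through the bis-silyl compound F4; mild methanolysis of its silyl ester would leave the seco hydroxy acid F5. A Shiina macrolactonisation (2-methyl-6-nitrobenzoic anhydride, DMAP, CH2Cl2, high dilution) closes the acyl–oxygen bond with retention at C14 and gives 22.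

2. Step 10. Syn-addition of the silylmethylcopper reagent to a terminal alkyne that also carries two alkyl halides may be slow, and the alkenyl metal may be lost by protonation or homocoupling before it is benzylated. The fallback separates the two events and reverses the polarity of the C1–C2 coupling; it sets out from 8 and 11 and returns at 14. The alkenylcopper 12 is quenched with iodine to give the (Z)-alkenyl iodide F6, which can be purified. Separately, 11 is converted with zinc dust and LiCl in THF into the benzylic zinc bromide F7. Negishi coupling of F6 with F7 (Pd(PPh3)4, THF, rt) gives 14 with retention of the alkene geometry.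

3. Step 17. The cationic palladium/silver/peroxide medium may open or rearrange the trisubstituted epoxide, and coordination by the neighbouring ester may divert part of the oxidation to the aldehyde. The fallback postpones the epoxidation until the ketone chemistry is finished; it sets out from 15 and returns at 24. Saponification of 15 as in step 13 gives the hydroxy acid F8. Silylation as in step 14 passes through the bis-silyl compound F9 to the silyl ether acid F10. Cross-metathesis with 20 gives the triene seco acid F11, and the iridium macrolactonisation of step 16 gives the epoxide-free vinyl macrolactone F12. Wacker oxidation, now without an epoxide present, gives the ketone F13, and organocerium methyl addition gives the tertiary alcohol F14. A final Shi epoxidation with the L-fructose-derived ketone, selective for the only trisubstituted alkene, returns 24.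

**Further compounds**
F1 | step 16 | methyl ester and triisopropylsilyl ether analogue of 21 (cross-metathesis product of 16 with 20) | C=C1CC[C@H](Br)[C@@](C)(CC[C@@H]2O[C@@]2(C)CC/C=C/COC(=O)OC)[C@@H]1Cc1cc(ccc1O[Si](C(C)C)(C(C)C)C(C)C)C(=O)OC
F2 | step 16 | (14S)-allylic alcohol methyl ester (C14 bears OH and vinyl; phenol as triisopropylsilyl ether) | C=C1CC[C@H](Br)[C@@](C)(CC[C@@H]2O[C@@]2(C)CC[C@H](O)C=C)[C@@H]1Cc1cc(ccc1O[Si](C(C)C)(C(C)C)C(C)C)C(=O)OC
F3 | step 16 | (14S)-dihydroxy acid (free phenol, free C14 alcohol, free acid) | C=C1CC[C@H](Br)[C@@](C)(CC[C@@H]2O[C@@]2(C)CC[C@H](O)C=C)[C@@H]1Cc1cc(ccc1O)C(=O)O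
F4 | step 16 | bis-silyl compound (aryl tert-butyldimethylsilyl ether and silyl ester, free C14 alcohol) | C=C1CC[C@H](Br)[C@@](C)(CC[C@@H]2O[C@@]2(C)CC[C@H](O)C=C)[C@@H]1Cc1cc(ccc1O[Si](C)(C)C(C)(C)C)C(=O)O[Si](C)(C)C(C)(C)C
F5 | step 16 | seco hydroxy acid (aryl tert-butyldimethylsilyl ether, free acid, (14S)-allylic alcohol) | C=C1CC[C@H](Br)[C@@](C)(CC[C@@H]2O[C@@]2(C)CC[C@H](O)C=C)[C@@H]1Cc1cc(ccc1O[Si](C)(C)C(C)(C)C)C(=O)O
F6 | step 10 | (Z)-alkenyl iodide, [(2Z,5S,6R,9E)-5-bromo-6-chloro-2-(iodomethylidene)-6,10-dimethyltetradeca-9,13-dien-1-yl]trimethylsilane (iodine cis to CH2SiMe3) | C[Si](C)(C)C/C(=C\I)CC[C@H](Br)[C@@](Cl)(C)CC/C=C(\C)CCC=C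
F7 | step 10 | benzylic zinc bromide from 11 | COC(=O)c1ccc(O[Si](C(C)C)(C(C)C)C(C)C)c(C[Zn]Br)c1
F8 | step 17 | epoxide-free hydroxy acid (C10=C11 E-alkene, free phenol) | C=C1CC[C@H](Br)[C@@](C)(CC/C=C(\C)CCC=C)[C@@H]1Cc1cc(ccc1O)C(=O)O
F9 | step 17 | epoxide-free bis-silyl compound (aryl silyl ether and silyl ester) | C=C1CC[C@H](Br)[C@@](C)(CC/C=C(\C)CCC=C)[C@@H]1Cc1cc(ccc1O[Si](C)(C)C(C)(C)C)C(=O)O[Si](C)(C)C(C)(C)C
F10 | step 17 | epoxide-free silyl ether acid | C=C1CC[C@H](Br)[C@@](C)(CC/C=C(\C)CCC=C)[C@@H]1Cc1cc(ccc1O[Si](C)(C)C(C)(C)C)C(=O)O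
F11 | step 17 | epoxide-free seco acid with (E)-allylic methyl carbonate | C=C1CC[C@H](Br)[C@@](C)(CC/C=C(\C)CC/C=C/COC(=O)OC)[C@@H]1Cc1cc(ccc1O[Si](C)(C)C(C)(C)C)C(O)=O
F12 | step 17 | epoxide-free C14-vinyl macrolactone silyl ether (C10=C11 E-alkene in the ring, 14S) | C=C1CC[C@H](Br)[C@@]2(C)CC/C=C(\C)CC[C@@H](C=C)OC(=O)c3ccc(O[Si](C)(C)C(C)(C)C)c(c3)C[C@H]12
F13 | step 17 | epoxide-free C14-acetyl macrolactone silyl ether | C=C1CC[C@H](Br)[C@@]2(C)CC/C=C(\C)CC[C@@H](C(C)=O)OC(=O)c3ccc(O[Si](C)(C)C(C)(C)C)c(c3)C[C@H]12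
F14 | step 17 | epoxide-free tertiary alcohol macrolactone silyl ether | C=C1CC[C@H](Br)[C@@]2(C)CC/C=C(\C)CC[C@@H](C(C)(C)O)OC(=O)c3ccc(O[Si](C)(C)C(C)(C)C)c(c3)C[C@H]12
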